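## The problem

The target is a flavone, a 4H-chromen-4-one. Its benzo ring A carries oxygen at C-5, C-7 and C-8 in addition to the ring oxygen O-1 on C-8a; ring C carries a methoxy group at C-3 and a 4-hydroxy-3-methoxyphenyl ring B at C-2. There is no stereocentre, so the task is one of regiochemistry and chemoselectivity. Six oxygens on the periphery must end as three methyl ethers (O-3, O-8, O-3'), one prenyl ether (O-7) and two free hydroxyls (O-5, O-4'). Ring A is the hard part: an aryl ketone with oxygen on both ortho carbons can close the pyranone through either of them, giving the 8-methoxy or the 6-methoxy series, and acid can interconvert the two (Wessely–Moser rearrangement). The prenyl ether is the fragile group. It is lost to strong protic or Lewis acid and to hydrogenolysis, its alkene is attacked by peracids and halogen, and it undergoes Claisen rearrangement on strong heating, so such operations must come before it is introduced and the final deprotection must be mild. The two hydroxyls that stay free need temporary groups that survive lithium amides and hot carbonate and still come off without harming the allylic ether. The feature that makes the key step possible is that C-8a lies between C-8 (methoxy) and C-4a, which bears the C-4 carbonyl. If C-8a carries bromine and C-4, C-3 and C-2 are present as a 1,3-diketone, the enol oxygen on C-2 is placed to displace the bromide in a six-membered closure, so the position of one halogen decides the 8-methoxy pattern.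

## Retrosynthesis

**Target 21 to flavone 20.** Only the two O–CH2 bonds of methoxymethyl ethers on O-5 and O-4' are cut. An acetal is chosen because it withstands amide bases, an organolithium and hot carbonate, and leaves under dilute acid at room temperature, where an aryl prenyl ether ionises much more slowly. Benzyl ethers would need hydrogenolysis or a Lewis acid, and silyl ethers would not survive the carbonate of the ring closure. The forward step must remove two acetals and leave the allylic ether.

**Flavone 20 to diketone 19.** The O-1–C-8a bond is cut. The neighbouring cut at O-1–C-2 (cyclodehydration of an ortho-hydroxyaryl diketone) is the classical one, but it leaves the choice between two ortho oxygens and hence the 6- versus 8-methoxy question. A cut at C-2–C-1' would need a 2-halo-3-methoxychromone that is no easier to make. With bromine on the future C-8a and an acetal on the other ortho oxygen, only one closure is possible. Precursor 19 has no ring C and consists of two benzene rings joined by a three-carbon chain. The forward reaction is a copper-catalysed O-arylation of a diketone enolate that must tolerate the acetals and the prenyl ether.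

**Diketone 19 to aldol 18, then to aldehyde 11 and ketone 16.** The bond between the ring A carbonyl carbon (future C-4) and the methoxy-bearing carbon (future C-3) is cut. A Claisen-type acylation at the same bond would require an ester flanked by two ortho substituents, which is a poor electrophile; an aldehyde at that position is still reactive. Ketone 16 has a single enolisable position, so the aldol addition has no regiochemical issue, and oxidation of 18 then gives 19. The cut is convergent, giving two fragments of similar size. The stereocentres of 18 need no control because both disappear.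

**Ketone 16 to aryl bromide 13 and amide 14; 13 to phenol 12.** The aryl–carbonyl bond is cut. Adding the aryllithium from 13 to the Weinreb amide 14 brings in the methoxymethyl ketone in one operation. This avoids alpha-functionalisation of an acetophenone, where alpha-halogenation and methoxide displacement tend to give epoxy ethers and generate acid that endangers the acetal. 13 is the protected form of commercial 12.

**Aldehyde 11 to silyl ether 8 and prenyl bromide 9; 8 to salicylaldehyde 7; 7 to phenol 5.** First the O-7–prenyl bond is cut, so that the alkene enters only after the peracid step. Then the acetal is removed, and then the C–CHO bond. The formyl group must go onto the one ring carbon that lies between the phenolic oxygen and bromine. A magnesium phenoxide delivers formaldehyde only to ortho carbons, and the bulky triisopropylsilyl ether in 5 shields the other ortho position. Phenol 5 is a simple tetrasubstituted benzene.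

**Phenol 5 to aldehyde 3, to 2, to 1.** The C–O bond at the future C-5 is traced back to a C–CHO bond (Baeyer–Villiger oxidation); the formyl group of 1 marks the position para to the future 8-methoxy group where this oxygen belongs. 3 comes from 2 by silylation, and 2 from commercial 1 by methylation of the more acidic hydroxyl. Starting material 1 already has bromine next to the oxygen that becomes the 8-methoxy group, so no regioselective halogenation is needed and none has to be done in the presence of the alkene.

## Roads not taken

**Alternative 1:** Ring A is disconnected at C-4a–C-5 and grown onto a finished 2-aryl-3-methoxypyranone from a four-carbon ring. Cyclobutenone A2 would open on heating in a four-electron electrocyclic step to a dienylketene, whose ketene carbon closes in a six-electron step onto the free ring carbon of the pyranone next to the carbonyl. Tautomerisation gives flavone A1 with the 5-hydroxyl free and benzyl ethers on O-7 and O-4'. Its merit is that all ring A substituents are placed by construction, with no 6/8 ambiguity and no protecting-group exchange on ring A; in these respects it equals or betters the chosen plan. Its weak points lie on both sides of the key step. A2 needs a pyranone metalated next to its ring oxygen (a species prone to ring opening), added to the right carbonyl of a squaric acid derivative, followed by methylation of a tertiary alkoxide. After A1, the benzyl ethers must be removed by hydrogenolysis, which is incompatible with a prenyl ether. The prenyl group would therefore be introduced last, with O-7 and O-4' both free and competing. The chosen plan has more steps on ring A, but each is a standard reaction from a commercial benzaldehyde and the prenyl group is introduced once, on a single free oxygen.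

**Alternative 2:** The same ring A bonds are formed, but the four-membered ring is made in the flask. Dehydrochlorination of acid chloride A4 by a tertiary amine gives a ketene that adds across silyloxyalkyne A5 in a (2+2) manner; ring opening and six-electron closure then form C-5–C-6, C-7–C-8 and C-4a–C-5 and give flavone A3. In the endgame this route is better than the chosen one. A3 has the 5-hydroxyl free and chelated, a silyl ether on O-7 that fluoride converts directly into the phenoxide for prenylation, and only one acetal left to remove. The weakness is the cascade and its substrate. A4 is a racemic alpha-methoxy acid chloride on a polysubstituted pyranone that needs its own multistep synthesis. The ketene is doubly substituted and hindered, so dimerisation and reaction at the pyranone carbonyl compete with the (2+2) addition. A5 is moisture-sensitive, and three C–C bonds must form in one operation on a heteroaryl ketene of unproven behaviour. The chosen plan offsets its longer ring A sequence with a ring closure that forms one C–O bond by a well-known catalytic reaction and has only one possible regiochemical outcome.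

**Alternative 3:** Ring A is disconnected at C-6–C-7 and closed in the manner of a polyketide. Methoxide would convert the acetyl group of pyranone A7 into its enolate, which attacks the methoxyacetate ester; the resulting cyclic diketone aromatises to the 5,7-diol A6. The merits are a cheap starting material, kojic acid A8, which already contains the pyranone and the 3-oxygen, no halogen or transition metal, and a selective final alkylation, since the 7-hydroxyl of A6 is far more acidic than the chelated 5-hydroxyl. The cost is the synthesis of A7: three different carbon substituents (an aryl group, an acetyl group and a homologated methoxyacetate arm) must be attached to A8, a long linear sequence with little close precedent. In addition, the pyranone is itself open to conjugate attack and ring opening by methoxide under the Claisen conditions. On step economy after the key step this route is at least as good as the chosen one; the chosen plan has the advantage of a short, convergent synthesis of its cyclisation substrate 19 from two simple benzenes by standard reactions.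

Key step: step 11

Remark on the chemistry: compounds 1, 9, 12 and 14 are taken as purchasable. Aldol 18 is carried on as a mixture of racemic diastereomers and diketone 19 as a racemate, because both centres become trigonal in 20.

## Route

Step 1
Reactants: 1 3-bromo-4,5-dihydroxybenzaldehyde
Product: 2 3-bromo-5-hydroxy-4-methoxybenzaldehyde
Conditions: MeI, Li2CO3, DMF, 40 °C
Reagents that add atoms: iodomethane, CI
Why: The 4-hydroxyl, para to the formyl group and ortho to bromine, is much the more acidic, so the weak base forms only its phenoxide and Williamson methylation should stop at the monoether, as in the known 4-O-selective alkylation of 3,4-dihydroxybenzaldehydes.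

Step 2
Reactants: 2 3-bromo-5-hydroxy-4-methoxybenzaldehyde
Product: 3 3-bromo-4-methoxy-5-[(triisopropylsilyl)oxy]benzaldehyde
Conditions: TIPSCl, imidazole, DMF, rt
Reagents that add atoms: chlorotri(propan-2-yl)silane, CC(C)[Si](Cl)(C(C)C)C(C)C
Why: Imidazole-promoted silylation of a phenol; the bulky silyl ether is inert to peracid and mild base, shields the adjacent ring position in step 4 and is later removed by fluoride without touching an acetal.

Step 3
Reactants: 3 3-bromo-4-methoxy-5-[(triisopropylsilyl)oxy]benzaldehyde
Product: 5 3-bromo-4-methoxy-5-[(triisopropylsilyl)oxy]phenol, via aryl formate 4 (not isolated)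
Conditions: mCPBA, CH2Cl2, 0 °C to rt; then Et3N, MeOH, rt
Reagents that add atoms: 3-chloroperoxybenzoic acid, OOC(=O)c1cccc(Cl)c1
Why: Baeyer–Villiger oxidation of an electron-rich benzaldehyde, in which the para methoxy group favours aryl migration, gives the formate, and amine-catalysed methanolysis releases the phenol; the peracid is used here because no alkene is present yet.

Step 4
Reactants: 5 3-bromo-4-methoxy-5-[(triisopropylsilyl)oxy]phenol
Product: 7 2-bromo-6-hydroxy-3-methoxy-4-[(triisopropylsilyl)oxy]benzaldehyde, via hydroxymethylphenol 6 (not isolated)
Conditions: MgCl2, Et3N, (CH2O)n, MeCN, reflux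
Reagents that add atoms: formaldehyde (as paraformaldehyde), C=O
Why: Casnati–Skattebøl ortho-formylation: the magnesium phenoxide delivers formaldehyde to an ortho carbon and a second formaldehyde oxidises the benzylic alkoxide by hydride transfer; the ortho carbon next to bromine is para to the silyloxy donor and not shielded by the triisopropylsilyl group, so it should react in preference to the other.

Step 5
Reactants: 7 2-bromo-6-hydroxy-3-methoxy-4-[(triisopropylsilyl)oxy]benzaldehyde
Product: 8 2-bromo-3-methoxy-6-(methoxymethoxy)-4-[(triisopropylsilyl)oxy]benzaldehyde
Conditions: MOMCl, iPr2NEt, CH2Cl2, 0 °C to rt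
Reagents that add atoms: chloromethyl methyl ether, COCCl
Why: O-alkylation of the salicylaldehyde hydroxyl with an alpha-chloro ether and a hindered amine; the acetal blocks the oxygen that could otherwise compete in ring closure and is stable to all basic steps that follow.

Step 6
Reactants: 8 2-bromo-3-methoxy-6-(methoxymethoxy)-4-[(triisopropylsilyl)oxy]benzaldehyde; 9 1-bromo-3-methylbut-2-ene (prenyl bromide)
Product: 11 2-bromo-3-methoxy-6-(methoxymethoxy)-4-[(3-methylbut-2-en-1-yl)oxy]benzaldehyde, via cesium phenolate 10 (not isolated)
Conditions: CsF, DMF, rt
Reagents that add atoms: none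
Why: Fluoride cleaves the aryl silyl ether, helped by the para formyl group that stabilises the phenoxide, and the cesium phenoxide is alkylated in the same flask at the primary carbon of the allylic bromide (SN2), a known one-pot desilylation–alkylation.

Step 7
Reactants: 12 4-bromo-2-methoxyphenol
Product: 13 4-bromo-2-methoxy-1-(methoxymethoxy)benzene
Conditions: MOMCl, iPr2NEt, CH2Cl2, 0 °C to rt
Reagents that add atoms: chloromethyl methyl ether, COCCl
Why: Routine acetal protection of a phenol; the ether tolerates the organolithium of step 8 and is removed together with the ring A acetal in step 12.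

Step 8
Reactants: 13 4-bromo-2-methoxy-1-(methoxymethoxy)benzene; 14 N,2-dimethoxy-N-methylacetamide
Product: 16 2-methoxy-1-[3-methoxy-4-(methoxymethoxy)phenyl]ethan-1-one, via aryllithium 15 (not isolated)
Conditions: n-BuLi, THF, −78 °C; then 14, −78 to 0 °C; aq NH4Cl
Reagents that add atoms: none
Why: Bromine–lithium exchange outruns ortho-deprotonation at −78 °C, and the aryllithium adds only once to the Weinreb amide because the chelated tetrahedral adduct persists until work-up (Weinreb ketone synthesis).

Step 9
Reactants: 16 2-methoxy-1-[3-methoxy-4-(methoxymethoxy)phenyl]ethan-1-one; 11 2-bromo-3-methoxy-6-(methoxymethoxy)-4-[(3-methylbut-2-en-1-yl)oxy]benzaldehyde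
Product: 18 3-{2-bromo-3-methoxy-6-(methoxymethoxy)-4-[(3-methylbut-2-en-1-yl)oxy]phenyl}-3-hydroxy-2-methoxy-1-[3-methoxy-4-(methoxymethoxy)phenyl]propan-1-one (mixture of racemic syn and anti diastereomers), via lithium enolate 17 (not isolated)
Conditions: LiN(SiMe3)2, THF, −78 °C; then 11, −78 °C; aq NH4Cl at −78 °C
Reagents that add atoms: none
Why: Directed aldol addition of a preformed lithium enolate (the ketone has one enolisable position) to a non-enolisable aldehyde, quenched cold to suppress retro-aldol cleavage; the two new stereocentres are set without control, which is harmless because both are removed in steps 10 and 11.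

Step 10
Reactants: 18 3-{2-bromo-3-methoxy-6-(methoxymethoxy)-4-[(3-methylbut-2-en-1-yl)oxy]phenyl}-3-hydroxy-2-methoxy-1-[3-methoxy-4-(methoxymethoxy)phenyl]propan-1-one
Product: 19 1-{2-bromo-3-methoxy-6-(methoxymethoxy)-4-[(3-methylbut-2-en-1-yl)oxy]phenyl}-2-methoxy-3-[3-methoxy-4-(methoxymethoxy)phenyl]propane-1,3-dione (racemic)
Conditions: Dess–Martin periodinane, CH2Cl2, 0 °C to rt
Reagents that add atoms: none
Why: Dess–Martin oxidation converts beta-hydroxy ketones into 1,3-diketones under near-neutral conditions that leave the trisubstituted alkene, the aryl bromide and both acetals untouched; the carbinol centre disappears and the remaining centre is racemic and enolisable.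

Step 11
Reactants: 19 1-{2-bromo-3-methoxy-6-(methoxymethoxy)-4-[(3-methylbut-2-en-1-yl)oxy]phenyl}-2-methoxy-3-[3-methoxy-4-(methoxymethoxy)phenyl]propane-1,3-dione
Product: 20 3,8-dimethoxy-5-(methoxymethoxy)-2-[3-methoxy-4-(methoxymethoxy)phenyl]-7-[(3-methylbut-2-en-1-yl)oxy]-4H-chromen-4-one
Conditions: CuI (10 mol %), 1,10-phenanthroline (20 mol %), Cs2CO3, DMF, 90 °C, Ar
Reagents that add atoms: none
Why: Cs2CO3 removes the acidic proton between the two carbonyls of 19 and the enolate is passed to the phenanthroline-bound monovalent copper centre. The C-8a–Br bond, ortho to the carbonyl that tethers the enolate, should then undergo oxidative addition to a chelated trivalent copper aryl enolate, and C–O reductive elimination joins the enol oxygen on C-2 to C-8a and regenerates monovalent copper. The closest known reaction type is the copper-catalysed intramolecular Ullmann O-arylation of 1-(2-haloaryl)-1,3-diketones to chromones and flavones. Ring C closes as a six-membered ring by ipso substitution at an aromatic carbon (6-exo type), with bromide leaving outside the new ring. No stereocentre is formed; the racemic centre of 19 becomes the trigonal C-3 of 20. O-arylation is secured over C-arylation by ring size, since attack through the central carbon or through the other enolate oxygen would need a four-membered ring. The 8-methoxy pattern is fixed by the position of bromine, and the acetal on the other ortho oxygen excludes the cyclodehydration that would give the 6-methoxy isomer. Carbonate in dry DMF at 90 °C should leave the prenyl ether (well below Claisen temperatures) and both acetals intact.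

Step 12
Reactants: 20 3,8-dimethoxy-5-(methoxymethoxy)-2-[3-methoxy-4-(methoxymethoxy)phenyl]-7-[(3-methylbut-2-en-1-yl)oxy]-4H-chromen-4-one
Product: 21 5-hydroxy-2-(4-hydroxy-3-methoxyphenyl)-3,8-dimethoxy-7-[(3-methylbut-2-en-1-yl)oxy]-4H-chromen-4-one (5,4'-dihydroxy-3,8,3'-trimethoxy-7-prenyloxyflavone)
Conditions: HCl (about 1 M), MeOH/THF, rt
Reagents that add atoms: none
Why: Acid-catalysed transacetalisation to methanol removes both methoxymethyl ethers, the one on O-5 assisted by the peri carbonyl, while an aryl prenyl ether ionises much more slowly in dilute acid at room temperature; the reaction is to be stopped as soon as both acetals are gone.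

## Compound list

1 | 3-bromo-4,5-dihydroxybenzaldehyde | O=Cc1cc(O)c(O)c(Br)c1 | starting material
2 | 3-bromo-5-hydroxy-4-methoxybenzaldehyde | O=Cc1cc(O)c(OC)c(Br)c1 | intermediate
3 | 3-bromo-4-methoxy-5-[(triisopropylsilyl)oxy]benzaldehyde | O=Cc1cc(O[Si](C(C)C)(C(C)C)C(C)C)c(OC)c(Br)c1 | intermediate
4 | 3-bromo-4-methoxy-5-[(triisopropylsilyl)oxy]phenyl formate | O=COc1cc(O[Si](C(C)C)(C(C)C)C(C)C)c(OC)c(Br)c1 | intermediate (not isolated)
5 | 3-bromo-4-methoxy-5-[(triisopropylsilyl)oxy]phenol | Oc1cc(O[Si](C(C)C)(C(C)C)C(C)C)c(OC)c(Br)c1 | intermediate
6 | 3-bromo-2-(hydroxymethyl)-4-methoxy-5-[(triisopropylsilyl)oxy]phenol (present as its magnesium salt) | OCc1c(O)cc(O[Si](C(C)C)(C(C)C)C(C)C)c(OC)c1Br | intermediate (not isolated)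
7 | 2-bromo-6-hydroxy-3-methoxy-4-[(triisopropylsilyl)oxy]benzaldehyde | O=Cc1c(O)cc(O[Si](C(C)C)(C(C)C)C(C)C)c(OC)c1Br | intermediate
8 | 2-bromo-3-methoxy-6-(methoxymethoxy)-4-[(triisopropylsilyl)oxy]benzaldehyde | O=Cc1c(OCOC)cc(O[Si](C(C)C)(C(C)C)C(C)C)c(OC)c1Br | intermediate
9 | 1-bromo-3-methylbut-2-ene (prenyl bromide) | CC(C)=CCBr | starting material
10 | cesium 3-bromo-4-formyl-2-methoxy-5-(methoxymethoxy)phenolate | [Cs+].[O-]c1cc(OCOC)c(C=O)c(Br)c1OC | intermediate (not isolated)
11 | 2-bromo-3-methoxy-6-(methoxymethoxy)-4-[(3-methylbut-2-en-1-yl)oxy]benzaldehyde | O=Cc1c(OCOC)cc(OCC=C(C)C)c(OC)c1Br | intermediate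
12 | 4-bromo-2-methoxyphenol | COc1cc(Br)ccc1O | starting material
13 | 4-bromo-2-methoxy-1-(methoxymethoxy)benzene | COCOc1ccc(Br)cc1OC | intermediate
14 | N,2-dimethoxy-N-methylacetamide | COCC(=O)N(C)OC | starting material
15 | [3-methoxy-4-(methoxymethoxy)phenyl]lithium | [Li]c1ccc(OCOC)c(OC)c1 | intermediate (not isolated)
16 | 2-methoxy-1-[3-methoxy-4-(methoxymethoxy)phenyl]ethan-1-one | COCC(=O)c1ccc(OCOC)c(OC)c1 | intermediate
17 | lithium (Z)-2-methoxy-1-[3-methoxy-4-(methoxymethoxy)phenyl]ethen-1-olate (chelated Z geometry expected, without consequence) | [Li+].[O-]/C(=C\OC)c1ccc(OCOC)c(OC)c1 | intermediate (not isolated)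
18 | 3-{2-bromo-3-methoxy-6-(methoxymethoxy)-4-[(3-methylbut-2-en-1-yl)oxy]phenyl}-3-hydroxy-2-methoxy-1-[3-methoxy-4-(methoxymethoxy)phenyl]propan-1-one, mixture of racemic syn and anti diastereomers | COCOc1cc(OCC=C(C)C)c(OC)c(Br)c1C(O)C(OC)C(=O)c1ccc(OCOC)c(OC)c1 | intermediate
19 | 1-{2-bromo-3-methoxy-6-(methoxymethoxy)-4-[(3-methylbut-2-en-1-yl)oxy]phenyl}-2-methoxy-3-[3-methoxy-4-(methoxymethoxy)phenyl]propane-1,3-dione, racemic | COCOc1cc(OCC=C(C)C)c(OC)c(Br)c1C(=O)C(OC)C(=O)c1ccc(OCOC)c(OC)c1 | intermediate
20 | 3,8-dimethoxy-5-(methoxymethoxy)-2-[3-methoxy-4-(methoxymethoxy)phenyl]-7-[(3-methylbut-2-en-1-yl)oxy]-4H-chromen-4-one | COc1c(-c2ccc(OCOC)c(OC)c2)oc2c(OC)c(OCC=C(C)C)cc(OCOC)c2c1=O | intermediate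
21 | 5-hydroxy-2-(4-hydroxy-3-methoxyphenyl)-3,8-dimethoxy-7-[(3-methylbut-2-en-1-yl)oxy]-4H-chromen-4-one | COc1cc(-c2oc3c(OC)c(OCC=C(C)C)cc(O)c3c(=O)c2OC)ccc1O | target

## Step count and risks

Total step count: 12. Longest linear sequence: 10 steps (steps 1 to 6, then 9 to 12, from 1 to 21). The ring B branch (steps 7 and 8) has 2 steps.

**Step 11 (key step).** The bromide sits on an electron-rich ring between two ortho substituents, so activation of the C–Br bond by copper may be slow. Reductive loss of bromine and base-induced retro-Claisen cleavage of the 2-methoxy diketone could then compete. The fallback sets out from 19 and puts the oxygen on C-8a first. A coupling catalysed by zerovalent palladium (Pd2(dba)3, a bulky biarylphosphine, Cs2CO3, DMF, 80 °C) with benzaldoxime as hydroxide surrogate should give 1-{2-hydroxy-3-methoxy-6-(methoxymethoxy)-4-[(3-methylbut-2-en-1-yl)oxy]phenyl}-2-methoxy-3-[3-methoxy-4-(methoxymethoxy)phenyl]propane-1,3-dione F1, in equilibrium with its cyclic hemiketal. Dehydration under non-acidic conditions (trifluoroacetic anhydride, pyridine) would close ring C in the classical way and return to the route at 20. The regiochemistry stays secured because the other ortho oxygen is still an acetal.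

**Step 4.** Formylation may go to the wrong ortho carbon (between hydroxyl and silyloxy) or be slow beside bromine. The fallback sets out from 5 and replaces phenoxide-directed formylation by directed metalation. Acetal protection gives 1-bromo-2-methoxy-5-(methoxymethoxy)-3-[(triisopropylsilyl)oxy]benzene F2. Deprotonation with LiN(iPr)2 in THF at −78 °C should occur at the carbon between bromine and the acetal oxygen, which is acidified by both, while the other position is screened by the silyl group. A DMF quench returns to the route at 8, bypassing 7.

**Step 9.** The aldehyde carries two ortho substituents, so addition may be incomplete and the crowded aldolate may revert on warming; the oxidation in step 10 then suffers as well. The fallback sets out from 11 and makes the diketone by acylation. Oxidation with Ag2O in aqueous NaOH gives 2-bromo-3-methoxy-6-(methoxymethoxy)-4-[(3-methylbut-2-en-1-yl)oxy]benzoic acid F3. 1,1'-Carbonyldiimidazole converts it into {2-bromo-3-methoxy-6-(methoxymethoxy)-4-[(3-methylbut-2-en-1-yl)oxy]phenyl}(1H-imidazol-1-yl)methanone F4. C-acylation of two equivalents of lithium enolate 17 with F4 returns to the route at 19, bypassing 18.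

**Step 12.** Acid may ionise the allylic C–O bond or add across the alkene before the less reactive acetal on O-4' is gone. The fallback sets out from 20 and removes everything on purpose. Warm methanolic HCl should give 5,7-dihydroxy-2-(4-hydroxy-3-methoxyphenyl)-3,8-dimethoxy-4H-chromen-4-one F5. One equivalent of prenyl bromide 9 with KHCO3 in DMF should then alkylate the 7-hydroxyl, the most acidic of the three (para to the carbonyl; the 5-hydroxyl is chelated and the 4'-hydroxyl less acidic), and return to the route at 21.

## Further compounds

F1 | step 11 | 1-{2-hydroxy-3-methoxy-6-(methoxymethoxy)-4-[(3-methylbut-2-en-1-yl)oxy]phenyl}-2-methoxy-3-[3-methoxy-4-(methoxymethoxy)phenyl]propane-1,3-dione (racemic) | COCOc1cc(OCC=C(C)C)c(OC)c(O)c1C(=O)C(OC)C(=O)c1ccc(OCOC)c(OC)c1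
F2 | step 4 | 1-bromo-2-methoxy-5-(methoxymethoxy)-3-[(triisopropylsilyl)oxy]benzene | COCOc1cc(Br)c(OC)c(O[Si](C(C)C)(C(C)C)C(C)C)c1
F3 | step 9 | 2-bromo-3-methoxy-6-(methoxymethoxy)-4-[(3-methylbut-2-en-1-yl)oxy]benzoic acid | OC(=O)c1c(OCOC)cc(OCC=C(C)C)c(OC)c1Br
F4 | step 9 | {2-bromo-3-methoxy-6-(methoxymethoxy)-4-[(3-methylbut-2-en-1-yl)oxy]phenyl}(1H-imidazol-1-yl)methanone | O=C(c1c(OCOC)cc(OCC=C(C)C)c(OC)c1Br)n1ccnc1
F5 | step 12 | 5,7-dihydroxy-2-(4-hydroxy-3-methoxyphenyl)-3,8-dimethoxy-4H-chromen-4-one | COc1cc(-c2oc3c(OC)c(O)cc(O)c3c(=O)c2OC)ccc1O
A1 | alternative 1 | 7-(benzyloxy)-2-[4-(benzyloxy)-3-methoxyphenyl]-5-hydroxy-3,8-dimethoxy-4H-chromen-4-one | COc1c(-c2ccc(OCc3ccccc3)c(OC)c2)oc2c(OC)c(OCc3ccccc3)cc(O)c2c1=O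
A2 | alternative 1 | 3-(benzyloxy)-4-{6-[4-(benzyloxy)-3-methoxyphenyl]-5-methoxy-4-oxo-4H-pyran-2-yl}-4-methoxycyclobut-2-en-1-one (racemic) | O=C1C=C(OCc2ccccc2)C1(OC)c1cc(=O)c(OC)c(-c2ccc(OCc3ccccc3)c(OC)c2)o1
A3 | alternative 2 | 5-hydroxy-3,8-dimethoxy-2-[3-methoxy-4-(methoxymethoxy)phenyl]-7-[(triisopropylsilyl)oxy]-4H-chromen-4-one | COc1c(-c2ccc(OCOC)c(OC)c2)oc2c(OC)c(O[Si](C(C)C)(C(C)C)C(C)C)cc(O)c2c1=O
A4 | alternative 2 | 2-methoxy-2-{5-methoxy-6-[3-methoxy-4-(methoxymethoxy)phenyl]-4-oxo-4H-pyran-2-yl}acetyl chloride (racemic) | COC(C(=O)Cl)c1cc(=O)c(OC)c(-c2ccc(OCOC)c(OC)c2)o1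
A5 | alternative 2 | (ethynyloxy)tri(propan-2-yl)silane | C#CO[Si](C(C)C)(C(C)C)C(C)C
A6 | alternative 3 | 5,7-dihydroxy-3,8-dimethoxy-2-[3-methoxy-4-(methoxymethoxy)phenyl]-4H-chromen-4-one | COc1c(-c2ccc(OCOC)c(OC)c2)oc2c(OC)c(O)cc(O)c2c1=O
A7 | alternative 3 | methyl 2-{3-acetyl-5-methoxy-6-[3-methoxy-4-(methoxymethoxy)phenyl]-4-oxo-4H-pyran-2-yl}-2-methoxyacetate (racemic) | COC(=O)C(OC)c1oc(-c2ccc(OCOC)c(OC)c2)c(OC)c(=O)c1C(C)=O
A8 | alternative 3 | kojic acid, 5-hydroxy-2-(hydroxymethyl)-4H-pyran-4-one | OCc1cc(=O)c(O)co1
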